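**Retrosynthetic overview**
- The target is the (3R)-isoflavan. The last operations are removal of two silyl ethers, Stille prenylation of a C6 bromide on ring A, and construction of the dimethylpyran on ring B from the 2'-phenol (propargyl ether, Claisen rearrangement, oxa-6π closure).
- The chroman ring (ring C) is closed first, by Mitsunobu etherification of the ring A phenol onto a primary alcohol. The pyran on ring B is the second and last ring formed.
- The primary alcohol comes from reductive removal of an Evans auxiliary. The C4 methylene comes from ionic deoxygenation of a benzylic aldol hydroxyl, done before any acid-sensitive alkene is present.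
- Key C3–C4 bond: boron-mediated Evans syn-aldol between the ring B arylacetyl oxazolidinone and the ring A benzaldehyde. This sets C3; the carbinol centre is later erased.
- Both fragments come from 2,4-dihydroxybenzaldehydes with three orthogonal phenol protecting groups: allyl, benzyl and triisopropylsilyl.

Assumption: compounds 1, 4 and 10 and all reagents named are bought. "Triisopropylsilyloxy" is the group OSi(i-Pr)3.

**Route**

Step 1
Reactants: 1 5-bromo-2,4-dihydroxybenzaldehyde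
Product: 2 5-bromo-2-hydroxy-4-(triisopropylsilyloxy)benzaldehyde
Conditions: i-Pr3SiCl (1.05 equiv), imidazole, CH2Cl2, 0 °C → rt
Reagents that add atoms: triisopropylsilyl chloride, CC(C)[Si](Cl)(C(C)C)C(C)C
Why: Selective silyl ether formation, because the 2-OH is locked in a hydrogen bond to the aldehyde and only the free, more acidic 4-OH reacts.

Step 2
Reactants: 2 5-bromo-2-hydroxy-4-(triisopropylsilyloxy)benzaldehyde
Product: 3 2-(allyloxy)-5-bromo-4-(triisopropylsilyloxy)benzaldehyde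
Conditions: allyl alcohol, PPh3, DIAD, THF, 0 °C → rt
Reagents that add atoms: allyl alcohol, C=CCO
Why: Mitsunobu etherification alkylates the acidic salicylaldehyde OH under neutral conditions, which avoids the carbonate bases that strip aryl silyl ethers.

Step 3
Reactants: 4 2,4-dihydroxybenzaldehyde
Product: 5 2-hydroxy-4-(triisopropylsilyloxy)benzaldehyde
Conditions: i-Pr3SiCl (1.05 equiv), imidazole, CH2Cl2, 0 °C → rt
Reagents that add atoms: triisopropylsilyl chloride, CC(C)[Si](Cl)(C(C)C)C(C)C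
Why: Selective silyl ether formation at the non-chelated 4-OH, as in step 1.

Step 4
Reactants: 5 2-hydroxy-4-(triisopropylsilyloxy)benzaldehyde
Product: 6 2-(benzyloxy)-4-(triisopropylsilyloxy)benzaldehyde
Conditions: BnOH, PPh3, DIAD, THF, 0 °C → rt
Reagents that add atoms: benzyl alcohol, OCc1ccccc1
Why: Mitsunobu etherification installs the benzyl ether that will mask the future pyran oxygen, again without base.

Step 5
Reactants: 6 2-(benzyloxy)-4-(triisopropylsilyloxy)benzaldehyde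
Product: 7 [3-(benzyloxy)-4-(2-methoxyethenyl)phenoxy]triisopropylsilane (E/Z mixture)
Conditions: MeOCH2PPh3Cl, KN(SiMe3)2, THF, 0 °C → rt
Reagents that add atoms: (methoxymethyl)triphenylphosphonium chloride, COC[P+](c1ccccc1)(c1ccccc1)c1ccccc1.[Cl-]
Why: Wittig one-carbon homologation of a non-enolisable aryl aldehyde to the enol ether; the alkene geometry is irrelevant.

Step 6
Reactants: 7 [3-(benzyloxy)-4-(2-methoxyethenyl)phenoxy]triisopropylsilane
Product: 8 2-[2-(benzyloxy)-4-(triisopropylsilyloxy)phenyl]acetaldehyde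
Conditions: 2 M aq HCl, THF, 40 °C; used crude
Reagents that add atoms: water, O
Why: Acid hydrolysis of the enol ether gives the arylacetaldehyde, and aryl triisopropylsilyl and benzyl ethers tolerate dilute aqueous acid.

Step 7
Reactants: 8 2-[2-(benzyloxy)-4-(triisopropylsilyloxy)phenyl]acetaldehyde
Product: 9 2-[2-(benzyloxy)-4-(triisopropylsilyloxy)phenyl]acetic acid
Conditions: NaClO2, NaH2PO4, 2-methylbut-2-ene, t-BuOH/H2O, 0 °C → rt
Reagents that add atoms: sodium chlorite, [Na+].[O-]Cl=O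
Why: Pinnick oxidation converts the aldehyde to the acid, with the alkene scavenger trapping HOCl before it can chlorinate the electron-rich ring.

Step 8
Reactants: 9 2-[2-(benzyloxy)-4-(triisopropylsilyloxy)phenyl]acetic acid; 10 (S)-4-benzyloxazolidin-2-one
Product: 12 (S)-4-benzyl-3-{2-[2-(benzyloxy)-4-(triisopropylsilyloxy)phenyl]acetyl}oxazolidin-2-one, via mixed pivalic anhydride 11 (not isolated)
Conditions: PivCl, Et3N, THF, −20 °C; then 10, LiCl, rt
Reagents that add atoms: none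
Why: N-acylation of the auxiliary through the mixed anhydride, which is attacked at its less hindered arylacetyl carbonyl.

Step 9
Reactants: 12 (S)-4-benzyl-3-{2-[2-(benzyloxy)-4-(triisopropylsilyloxy)phenyl]acetyl}oxazolidin-2-one; 3 2-(allyloxy)-5-bromo-4-(triisopropylsilyloxy)benzaldehyde
Product: 15 (S)-4-benzyl-3-{(2S,3S)-3-[2-(allyloxy)-5-bromo-4-(triisopropylsilyloxy)phenyl]-2-[2-(benzyloxy)-4-(triisopropylsilyloxy)phenyl]-3-hydroxypropanoyl}oxazolidin-2-one, via Z-dibutylboron enolate 13 (not isolated), via dibutylboron aldolate 14 (not isolated)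
Conditions: Bu2BOTf, i-Pr2NEt, CH2Cl2, −78 → 0 °C; then 3, −78 → 0 °C; then pH 7 buffer, MeOH, 30% H2O2, 0 °C
Reagents that add atoms: none
Why: Evans syn-aldol in which the Z-boron enolate reacts through a Zimmerman–Traxler chair on the face away from the auxiliary benzyl group, giving the (2S,3S) adduct; C2 is the future C3 of the isoflavan, and any epimer at C2 is a diastereomer removable by chromatography.

Step 10
Reactants: 15 the (2S,3S) aldol adduct
Product: 16 (S)-4-benzyl-3-{(2R)-3-[2-(allyloxy)-5-bromo-4-(triisopropylsilyloxy)phenyl]-2-[2-(benzyloxy)-4-(triisopropylsilyloxy)phenyl]propanoyl}oxazolidin-2-one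
Conditions: Et3SiH (5 equiv), CF3CO2H (10 equiv), CH2Cl2, −20 → 0 °C
Reagents that add atoms: none
Why: Ionic hydrogenation, in which the ortho,para-dioxygenated benzylic alcohol ionises readily and the cation is reduced by the silane; the stereocentre is untouched and its descriptor changes from S to R only because the priorities change.

Step 11
Reactants: 16 the (2R) imide
Product: 17 (2R)-3-[2-(allyloxy)-5-bromo-4-(triisopropylsilyloxy)phenyl]-2-[2-(benzyloxy)-4-(triisopropylsilyloxy)phenyl]propan-1-ol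
Conditions: LiBH4, MeOH (2 equiv), THF, 0 °C
Reagents that add atoms: none
Why: Reductive cleavage of the N-acyl oxazolidinone at the exocyclic carbonyl gives the primary alcohol at 0 °C, cold enough to avoid epimerising the alpha-aryl centre.

Step 12
Reactants: 17 the (2R) alcohol
Product: 18 2-{(2R)-2-[2-(benzyloxy)-4-(triisopropylsilyloxy)phenyl]-3-hydroxypropyl}-4-bromo-5-(triisopropylsilyloxy)phenol
Conditions: Pd(PPh3)4 (5 mol %), morpholine, THF, rt
Reagents that add atoms: none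
Why: Tsuji–Trost deallylation transfers the allyl group to morpholine at room temperature, where the electron-rich aryl bromide does not react with the catalyst.

Step 13
Reactants: 18 the phenol alcohol
Product: 19 (3R)-3-[2-(benzyloxy)-4-(triisopropylsilyloxy)phenyl]-6-bromo-7-(triisopropylsilyloxy)chromane
Conditions: PPh3, DIAD, THF (0.02 M), 0 °C → rt
Reagents that add atoms: none
Why: Intramolecular Mitsunobu etherification closes the six-membered chroman ring at the primary carbon, so the stereocentre is not involved; the only other ortho oxygen is still benzylated, which rules out dihydrobenzofuran formation.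

Step 14
Reactants: 19 the benzyl ether
Product: 20 2-[(3R)-6-bromo-7-(triisopropylsilyloxy)chroman-3-yl]-5-(triisopropylsilyloxy)phenol
Conditions: BCl3 (2.5 equiv), C6HMe5 (4 equiv), CH2Cl2, −78 °C; MeOH quench
Reagents that add atoms: none
Why: Lewis-acid debenzylation with pentamethylbenzene as cation scavenger removes the aryl benzyl ether at −78 °C without hydrogen, so the aryl bromide, silyl ethers and chroman ether survive.

Step 15
Reactants: 20 the phenol
Product: 21 (3R)-6-bromo-3-[2-(2-methylbut-3-yn-2-yloxy)-4-(triisopropylsilyloxy)phenyl]-7-(triisopropylsilyloxy)chromane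
Conditions: 3-chloro-3-methylbut-1-yne, DBU, CuCl2·2H2O (1 mol %), MeCN, 0 °C → rt
Reagents that add atoms: 3-chloro-3-methylbut-1-yne, CC(C)(Cl)C#C
Why: Copper-catalysed O-propargylation of the only free phenol with the tertiary propargylic chloride.

Step 16
Reactants: 21 the aryl propargyl ether
Product: 23 (3R)-6-bromo-3-[2,2-dimethyl-5-(triisopropylsilyloxy)-2H-chromen-8-yl]-7-(triisopropylsilyloxy)chromane, via ortho-allenylphenol 22 (not isolated)
Conditions: o-xylene, 145 °C, sealed tube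
Reagents that add atoms: none
Why: Aromatic propargyl Claisen rearrangement to the single free ortho carbon, followed by a 1,5-hydrogen shift and oxa-6π electrocyclisation, gives the 2,2-dimethylchromene with unambiguous regiochemistry.

Step 17
Reactants: 23 the aryl bromide
Product: 24 (3R)-3-[2,2-dimethyl-5-(triisopropylsilyloxy)-2H-chromen-8-yl]-6-(3-methylbut-2-en-1-yl)-7-(triisopropylsilyloxy)chromane
Conditions: Bu3SnCH2CH=CMe2 (2 equiv), Pd(PPh3)4 (10 mol %), DMF, 100 °C
Reagents that add atoms: tributyl(3-methylbut-2-en-1-yl)stannane, CCCC[Sn](CCCC)(CCCC)CC=C(C)C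
Why: Stille coupling under neutral, fluoride-free conditions puts the prenyl group on the carbon fixed by the bromine, reductive elimination occurring at the less hindered allyl terminus.

Step 18
Reactants: 24 the bis-silyl ether
Product: 25 (3R)-3-(5-hydroxy-2,2-dimethyl-2H-chromen-8-yl)-6-(3-methylbut-2-en-1-yl)chroman-7-ol
Conditions: Bu4NF (2.4 equiv), AcOH (2.4 equiv), THF, 0 °C
Reagents that add atoms: none
Why: Buffered fluoride desilylation frees both phenols without acid, so the prenyl group cannot cyclise onto the neighbouring hydroxyl and the chromene is left intact.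

**Compound list**
1 | 5-bromo-2,4-dihydroxybenzaldehyde | O=Cc1cc(Br)c(O)cc1O | starting material
2 | 5-bromo-2-hydroxy-4-(triisopropylsilyloxy)benzaldehyde | O=Cc1cc(Br)c(O[Si](C(C)C)(C(C)C)C(C)C)cc1O | intermediate
3 | 2-(allyloxy)-5-bromo-4-(triisopropylsilyloxy)benzaldehyde | O=Cc1cc(Br)c(O[Si](C(C)C)(C(C)C)C(C)C)cc1OCC=C | intermediate
4 | 2,4-dihydroxybenzaldehyde | O=Cc1ccc(O)cc1O | starting material
5 | 2-hydroxy-4-(triisopropylsilyloxy)benzaldehyde | O=Cc1ccc(O[Si](C(C)C)(C(C)C)C(C)C)cc1O | intermediate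
6 | 2-(benzyloxy)-4-(triisopropylsilyloxy)benzaldehyde | O=Cc1ccc(O[Si](C(C)C)(C(C)C)C(C)C)cc1OCc1ccccc1 | intermediate
7 | [3-(benzyloxy)-4-(2-methoxyethenyl)phenoxy]triisopropylsilane (E/Z mixture) | COC=Cc1ccc(O[Si](C(C)C)(C(C)C)C(C)C)cc1OCc1ccccc1 | intermediate
8 | 2-[2-(benzyloxy)-4-(triisopropylsilyloxy)phenyl]acetaldehyde | O=CCc1ccc(O[Si](C(C)C)(C(C)C)C(C)C)cc1OCc1ccccc1 | intermediate
9 | 2-[2-(benzyloxy)-4-(triisopropylsilyloxy)phenyl]acetic acid | OC(=O)Cc1ccc(O[Si](C(C)C)(C(C)C)C(C)C)cc1OCc1ccccc1 | intermediate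
10 | (S)-4-benzyloxazolidin-2-one | O=C1N[C@@H](Cc2ccccc2)CO1 | starting material
11 | 2-[2-(benzyloxy)-4-(triisopropylsilyloxy)phenyl]acetic pivalic anhydride | CC(C)(C)C(=O)OC(=O)Cc1ccc(O[Si](C(C)C)(C(C)C)C(C)C)cc1OCc1ccccc1 | intermediate
12 | (S)-4-benzyl-3-{2-[2-(benzyloxy)-4-(triisopropylsilyloxy)phenyl]acetyl}oxazolidin-2-one | O=C1OC[C@H](Cc2ccccc2)N1C(=O)Cc1ccc(O[Si](C(C)C)(C(C)C)C(C)C)cc1OCc1ccccc1 | intermediate
13 | (Z)-O-dibutylboryl enolate of 12 | CCCCB(CCCC)O/C(=C\c1ccc(O[Si](C(C)C)(C(C)C)C(C)C)cc1OCc1ccccc1)N1[C@@H](Cc2ccccc2)COC1=O | intermediate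
14 | O-dibutylboryl aldolate of 15 | O=C1OC[C@H](Cc2ccccc2)N1C(=O)[C@@H](c1ccc(O[Si](C(C)C)(C(C)C)C(C)C)cc1OCc1ccccc1)[C@H](OB(CCCC)CCCC)c1cc(Br)c(O[Si](C(C)C)(C(C)C)C(C)C)cc1OCC=C | intermediate
15 | (S)-4-benzyl-3-{(2S,3S)-3-[2-(allyloxy)-5-bromo-4-(triisopropylsilyloxy)phenyl]-2-[2-(benzyloxy)-4-(triisopropylsilyloxy)phenyl]-3-hydroxypropanoyl}oxazolidin-2-one | O=C1OC[C@H](Cc2ccccc2)N1C(=O)[C@@H](c1ccc(O[Si](C(C)C)(C(C)C)C(C)C)cc1OCc1ccccc1)[C@H](O)c1cc(Br)c(O[Si](C(C)C)(C(C)C)C(C)C)cc1OCC=C | intermediate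
16 | (S)-4-benzyl-3-{(2R)-3-[2-(allyloxy)-5-bromo-4-(triisopropylsilyloxy)phenyl]-2-[2-(benzyloxy)-4-(triisopropylsilyloxy)phenyl]propanoyl}oxazolidin-2-one | O=C1OC[C@H](Cc2ccccc2)N1C(=O)[C@@H](c1ccc(O[Si](C(C)C)(C(C)C)C(C)C)cc1OCc1ccccc1)Cc1cc(Br)c(O[Si](C(C)C)(C(C)C)C(C)C)cc1OCC=C | intermediate
17 | (2R)-3-[2-(allyloxy)-5-bromo-4-(triisopropylsilyloxy)phenyl]-2-[2-(benzyloxy)-4-(triisopropylsilyloxy)phenyl]propan-1-ol | OC[C@@H](c1ccc(O[Si](C(C)C)(C(C)C)C(C)C)cc1OCc1ccccc1)Cc1cc(Br)c(O[Si](C(C)C)(C(C)C)C(C)C)cc1OCC=C | intermediate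
18 | 2-{(2R)-2-[2-(benzyloxy)-4-(triisopropylsilyloxy)phenyl]-3-hydroxypropyl}-4-bromo-5-(triisopropylsilyloxy)phenol | OC[C@@H](c1ccc(O[Si](C(C)C)(C(C)C)C(C)C)cc1OCc1ccccc1)Cc1cc(Br)c(O[Si](C(C)C)(C(C)C)C(C)C)cc1O | intermediate
19 | (3R)-3-[2-(benzyloxy)-4-(triisopropylsilyloxy)phenyl]-6-bromo-7-(triisopropylsilyloxy)chromane | Brc1cc2c(cc1O[Si](C(C)C)(C(C)C)C(C)C)OC[C@@H](c1ccc(O[Si](C(C)C)(C(C)C)C(C)C)cc1OCc1ccccc1)C2 | intermediate
20 | 2-[(3R)-6-bromo-7-(triisopropylsilyloxy)chroman-3-yl]-5-(triisopropylsilyloxy)phenol | Brc1cc2c(cc1O[Si](C(C)C)(C(C)C)C(C)C)OC[C@@H](c1ccc(O[Si](C(C)C)(C(C)C)C(C)C)cc1O)C2 | intermediate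
21 | (3R)-6-bromo-3-[2-(2-methylbut-3-yn-2-yloxy)-4-(triisopropylsilyloxy)phenyl]-7-(triisopropylsilyloxy)chromane | Brc1cc2c(cc1O[Si](C(C)C)(C(C)C)C(C)C)OC[C@@H](c1ccc(O[Si](C(C)C)(C(C)C)C(C)C)cc1OC(C)(C)C#C)C2 | intermediate
22 | 2-[(3R)-6-bromo-7-(triisopropylsilyloxy)chroman-3-yl]-6-(3-methylbuta-1,2-dien-1-yl)-5-(triisopropylsilyloxy)phenol | Brc1cc2c(cc1O[Si](C(C)C)(C(C)C)C(C)C)OC[C@@H](c1ccc(O[Si](C(C)C)(C(C)C)C(C)C)c(C=C=C(C)C)c1O)C2 | intermediate
23 | (3R)-6-bromo-3-[2,2-dimethyl-5-(triisopropylsilyloxy)-2H-chromen-8-yl]-7-(triisopropylsilyloxy)chromane | Brc1cc2c(cc1O[Si](C(C)C)(C(C)C)C(C)C)OC[C@@H](c1ccc(O[Si](C(C)C)(C(C)C)C(C)C)c3c1OC(C)(C)C=C3)C2 | intermediate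
24 | (3R)-3-[2,2-dimethyl-5-(triisopropylsilyloxy)-2H-chromen-8-yl]-6-(3-methylbut-2-en-1-yl)-7-(triisopropylsilyloxy)chromane | CC(C)=CCc1cc2c(cc1O[Si](C(C)C)(C(C)C)C(C)C)OC[C@@H](c1ccc(O[Si](C(C)C)(C(C)C)C(C)C)c3c1OC(C)(C)C=C3)C2 | intermediate
25 | (3R)-3-(5-hydroxy-2,2-dimethyl-2H-chromen-8-yl)-6-(3-methylbut-2-en-1-yl)chroman-7-ol | CC(C)=CCc1cc2c(cc1O)OC[C@@H](c1ccc(O)c3c1OC(C)(C)C=C3)C2 | target

**Summary**
Total steps: 18. Longest linear sequence: 16 steps (steps 3 to 18, from 4 to 25). The ring A branch (steps 1 and 2) joins at step 9.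

**Steps most likely to fail**

Step 10, ionic deoxygenation. The benzylic cation can be captured by the benzyloxy oxygen of ring B, giving a 2-aryl-2,3-dihydrobenzofuran with loss of benzyl. It can also lose the para silyl group or eliminate. The fallback removes the hydroxyl through a radical and sets out from 15. LiBH4 (MeOH, THF, 0 °C) reduces the imide first to (1S,2R)-1-[2-(allyloxy)-5-bromo-4-(triisopropylsilyloxy)phenyl]-2-[2-(benzyloxy)-4-(triisopropylsilyloxy)phenyl]propane-1,3-diol F1. 1,1'-Thiocarbonyldiimidazole (DMAP cat., toluene, 80 °C) closes this to the cyclic thionocarbonate (4S,5R)-4-[2-(allyloxy)-5-bromo-4-(triisopropylsilyloxy)phenyl]-5-[2-(benzyloxy)-4-(triisopropylsilyloxy)phenyl]-1,3-dioxane-2-thione F2. Bu3SnH (1.2 equiv) with AIBN in toluene at 100 °C then breaks only the benzylic C–O bond (Barton–McCombie type), giving O-{(2R)-3-[2-(allyloxy)-5-bromo-4-(triisopropylsilyloxy)phenyl]-2-[2-(benzyloxy)-4-(triisopropylsilyloxy)phenyl]propyl} S-(tributylstannyl) thiocarbonate F3. Mild aqueous methanolysis of F3 gives alcohol 17, where the route is rejoined.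

Step 15, propargylation of the hindered phenol (and the Claisen step that depends on it). If 20 alkylates poorly, the pyran is built by aldehyde condensation instead, setting out from 20. Heating 20 with 3-methylbut-2-enal and PhB(OH)2 (propionic acid cat., toluene, reflux, Dean–Stark) gives (3R)-6-bromo-3-[4-(2-methylprop-1-en-1-yl)-2-phenyl-5-(triisopropylsilyloxy)-4H-1,3,2-benzodioxaborinin-8-yl]-7-(triisopropylsilyloxy)chromane F4 (both epimers at the new carbon). On continued heating F4 loses the boron unit and closes by oxa-6π electrocyclisation to chromene 23, where the route is rejoined; steps 15 and 16 are bypassed.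

Step 17, Stille prenylation. The bromide is electron-rich and flanked by a bulky silyl ether, and some branched (reverse-prenyl) isomer may form. The fallback sets out from 23 and makes the prenyl group in two operations. Stille coupling with Bu3SnCH2CH=CH2 (Pd(PPh3)4, DMF, 100 °C), which has no regiochemical ambiguity, gives (3R)-6-allyl-3-[2,2-dimethyl-5-(triisopropylsilyloxy)-2H-chromen-8-yl]-7-(triisopropylsilyloxy)chromane F5. Olefin cross-metathesis of F5 with excess 2-methylbut-2-ene, using RuCl2(=CHPh)(PCy3)(H2IMes) (the second-generation Grubbs catalyst) in CH2Cl2 at 40 °C, gives 24, where the route is rejoined.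

**Further compounds**
F1 | step 10 | (1S,2R)-1-[2-(allyloxy)-5-bromo-4-(triisopropylsilyloxy)phenyl]-2-[2-(benzyloxy)-4-(triisopropylsilyloxy)phenyl]propane-1,3-diol | OC[C@@H](c1ccc(O[Si](C(C)C)(C(C)C)C(C)C)cc1OCc1ccccc1)[C@H](O)c1cc(Br)c(O[Si](C(C)C)(C(C)C)C(C)C)cc1OCC=C
F2 | step 10 | (4S,5R)-4-[2-(allyloxy)-5-bromo-4-(triisopropylsilyloxy)phenyl]-5-[2-(benzyloxy)-4-(triisopropylsilyloxy)phenyl]-1,3-dioxane-2-thione | S=C1OC[C@@H](c2ccc(O[Si](C(C)C)(C(C)C)C(C)C)cc2OCc2ccccc2)[C@@H](c2cc(Br)c(O[Si](C(C)C)(C(C)C)C(C)C)cc2OCC=C)O1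
F3 | step 10 | O-{(2R)-3-[2-(allyloxy)-5-bromo-4-(triisopropylsilyloxy)phenyl]-2-[2-(benzyloxy)-4-(triisopropylsilyloxy)phenyl]propyl} S-(tributylstannyl) thiocarbonate | CCCC[Sn](CCCC)(CCCC)SC(=O)OC[C@@H](c1ccc(O[Si](C(C)C)(C(C)C)C(C)C)cc1OCc1ccccc1)Cc1cc(Br)c(O[Si](C(C)C)(C(C)C)C(C)C)cc1OCC=C
F4 | step 15 | (3R)-6-bromo-3-[4-(2-methylprop-1-en-1-yl)-2-phenyl-5-(triisopropylsilyloxy)-4H-1,3,2-benzodioxaborinin-8-yl]-7-(triisopropylsilyloxy)chromane | Brc1cc2c(cc1O[Si](C(C)C)(C(C)C)C(C)C)OC[C@@H](c1ccc(O[Si](C(C)C)(C(C)C)C(C)C)c3c1OB(c1ccccc1)OC3C=C(C)C)C2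
F5 | step 17 | (3R)-6-allyl-3-[2,2-dimethyl-5-(triisopropylsilyloxy)-2H-chromen-8-yl]-7-(triisopropylsilyloxy)chromane | C=CCc1cc2c(cc1O[Si](C(C)C)(C(C)C)C(C)C)OC[C@@H](c1ccc(O[Si](C(C)C)(C(C)C)C(C)C)c3c1OC(C)(C)C=C3)C2
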